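**Retrosynthetic overview**
- Target ⇒ cut the C6–CH2 bond (nickel-electrocatalytic reductive coupling, then acetate removal): 6-iodobiochanin A 5,7-diacetate + (S)-2-hydroxy-3-methylbut-3-enyl tosylate.
- Tosylate ⇒ (S)-3-methylbut-3-ene-1,2-diol ⇒ (S)-4-isopropenyl dioxolane ⇒ tertiary carbinol ⇒ methyl (R)-2,3-O-isopropylideneglycerate (D-mannitol derived), which carries the only stereocentre.
- Aryl iodide ⇒ biochanin A by C6 iodination and acetylation in one flask.
- Rings: none is built; the chromone and anisyl rings are bought in biochanin A, and the dioxolane ring of the glycerate is carried through steps 1–2 and opened in step 3.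

Assumption: the target is the (R)-enantiomer as drawn, 6-[(2R)-2-hydroxy-3-methylbut-3-enyl]biochanin A; biochanin A and methyl (R)-2,3-O-isopropylideneglycerate are catalogue compounds.

Step 1
Reactants: 1 methyl (4R)-2,2-dimethyl-1,3-dioxolane-4-carboxylate
Product: 2 2-[(4R)-2,2-dimethyl-1,3-dioxolan-4-yl]propan-2-ol
Conditions: MeMgBr (2.5 equiv), THF, 0 °C → rt; aq NH4Cl
Reagents that add atoms: methylmagnesium bromide, C[Mg]Br
Why: Double Grignard addition to the ester outruns enolisation of the α-alkoxy ester, so the purchased (R)-stereocentre passes unchanged into the tertiary carbinol and no new stereocentre is formed.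

Step 2
Reactants: 2 2-[(4R)-2,2-dimethyl-1,3-dioxolan-4-yl]propan-2-ol
Product: 3 (4S)-2,2-dimethyl-4-(prop-1-en-2-yl)-1,3-dioxolane
Conditions: SOCl2 (1.5 equiv), pyridine (5 equiv), CH2Cl2, −10 → 0 °C
Reagents that add atoms: none
Why: Chlorosulfite formation and pyridine-induced E2 dehydration of the tertiary alcohol remove one of six accessible methyl hydrogens rather than the single hindered ring hydrogen (whose loss would give a tetrasubstituted enol ether), giving the isopropenyl group without touching the dioxolane stereocentre (the descriptor changes from R to S only through the priority change).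

Step 3
Reactants: 3 (4S)-2,2-dimethyl-4-(prop-1-en-2-yl)-1,3-dioxolane
Product: 4 (2S)-3-methylbut-3-ene-1,2-diol
Conditions: Dowex 50W-X8 (H+ form), THF/H2O (1:1), 40 °C
Reagents that add atoms: none
Why: Acid-catalysed acetal hydrolysis cleaves only the O–C(acetal) bonds, so the carbinol C–O bond and its configuration are retained while the allylic alcohol tolerates the mild resin acid.

Step 4
Reactants: 4 (2S)-3-methylbut-3-ene-1,2-diol
Product: 5 (2S)-2-hydroxy-3-methylbut-3-en-1-yl 4-methylbenzenesulfonate
Conditions: TsCl (1.05 equiv), Bu2SnO (2 mol %), Et3N (1.1 equiv), CH2Cl2, 0 °C → rt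
Reagents that add atoms: 4-toluenesulfonyl chloride, Cc1ccc(cc1)S(Cl)(=O)=O
Why: Tin-catalysed regioselective sulfonylation of a terminal 1,2-diol through its stannylene acetal activates only the primary oxygen, leaving the secondary allylic hydroxyl and the stereocentre untouched.

Step 5
Reactants: 6 biochanin A
Product: 8 6-iodobiochanin A 5,7-diacetate [6-iodo-3-(4-methoxyphenyl)-4-oxo-4H-chromene-5,7-diyl diacetate], via 6-iodobiochanin A 7 (not isolated)
Conditions: NIS (1.0 equiv), DMF, 0 °C → rt, dark; then Ac2O, pyridine, DMAP (cat.), rt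
Reagents that add atoms: N-iodosuccinimide, O=C1CCC(=O)N1I; acetic anhydride, CC(=O)OC(C)=O
Why: Electrophilic aromatic iodination of the phloroglucinol-type ring is expected at C6, ortho to the chelated 5-hydroxyl whose hydrogen bond to the C4 carbonyl fixes enol character in the C5–C6 bond, one equivalent of NIS limits 6,8-diiodination, and DMAP-catalysed O-acetylation then masks both acidic phenols in the same flask (no stereocentre involved).

Step 6
Reactants: 5 (2S)-2-hydroxy-3-methylbut-3-en-1-yl 4-methylbenzenesulfonate; 8 6-iodobiochanin A 5,7-diacetate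
Product: 11 target CNP0352342.1 [5,7-dihydroxy-6-[(2R)-2-hydroxy-3-methylbut-3-en-1-yl]-3-(4-methoxyphenyl)-4H-chromen-4-one], via iodohydrin 9 (not isolated), via coupled diacetate 10 (not isolated)
Conditions: 5 (1.5 equiv), NaI (0.5 equiv), NiBr2·dme (10 mol %), 4,4'-di-tert-butyl-2,2'-bipyridine (12 mol %), DMA, undivided cell, Zn anode, Ni-foam cathode, constant current (2.5 F/mol), 40 °C; then aqueous work-up and NH3 (7 M in MeOH), 0 °C → rt
Reagents that add atoms: none
Why: Proposed new method: an iodide-relayed nickel-electrocatalytic cross-electrophile coupling of an unprotected 1,2-diol monotosylate with a 2,6-bis(acyloxy)aryl iodide, in which Finkelstein exchange gives iodohydrin 9, cathodically formed zerovalent nickel inserts into the C6–I bond of 8, monovalent nickel abstracts iodine from 9 to give a primary β-hydroxyalkyl radical that is captured at nickel faster than its homoallyl-to-cyclopropylcarbinyl rearrangement (about 10^3 to 10^4 per second), and reductive elimination from trivalent nickel forms the C6–CH2 bond while the Zn anode supplies the electrons and no base is present to close the iodohydrin to a vinyl epoxide; the stereocentre sits one carbon away from the radical and keeps all four of its bonds, so the purchased configuration is retained (the descriptor changes from S to R only through the priority change), and ammonolysis of the two aryl acetates then releases the target; the closest known reaction types are the nickel-catalysed reductive arylation of epoxides through iodohydrins with Mn powder and the nickel-electrocatalytic coupling of aryl halides with simple alkyl halides, neither shown for a free β-hydroxy sulfonate, for a radical bearing an allylic carbinol stereocentre, or for a di-ortho-oxygenated iodo-isoflavone.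

**Compound list**
1 | methyl (4R)-2,2-dimethyl-1,3-dioxolane-4-carboxylate (methyl 2,3-O-isopropylidene-D-glycerate) | COC(=O)[C@H]1COC(C)(C)O1 | starting material
2 | 2-[(4R)-2,2-dimethyl-1,3-dioxolan-4-yl]propan-2-ol | CC(C)(O)[C@H]1COC(C)(C)O1 | intermediate
3 | (4S)-2,2-dimethyl-4-(prop-1-en-2-yl)-1,3-dioxolane | C=C(C)[C@H]1COC(C)(C)O1 | intermediate
4 | (2S)-3-methylbut-3-ene-1,2-diol | C=C(C)[C@H](O)CO | intermediate
5 | (2S)-2-hydroxy-3-methylbut-3-en-1-yl 4-methylbenzenesulfonate | C=C(C)[C@H](O)COS(=O)(=O)c1ccc(C)cc1 | intermediate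
6 | biochanin A (5,7-dihydroxy-3-(4-methoxyphenyl)-4H-chromen-4-one) | COc1ccc(cc1)-c1coc2cc(O)cc(O)c2c1=O | starting material
7 | 6-iodobiochanin A (5,7-dihydroxy-6-iodo-3-(4-methoxyphenyl)-4H-chromen-4-one; formed in the flask) | COc1ccc(cc1)-c1coc2cc(O)c(I)c(O)c2c1=O | intermediate
8 | 6-iodobiochanin A 5,7-diacetate (6-iodo-3-(4-methoxyphenyl)-4-oxo-4H-chromene-5,7-diyl diacetate) | COc1ccc(cc1)-c1coc2cc(OC(C)=O)c(I)c(OC(C)=O)c2c1=O | intermediate
9 | iodohydrin, (2S)-1-iodo-3-methylbut-3-en-2-ol (formed in the flask) | C=C(C)[C@H](O)CI | intermediate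
10 | coupled diacetate, 6-[(2R)-2-hydroxy-3-methylbut-3-en-1-yl]-3-(4-methoxyphenyl)-4-oxo-4H-chromene-5,7-diyl diacetate (formed in the flask) | C=C(C)[C@H](O)Cc1c(OC(C)=O)cc2occ(-c3ccc(OC)cc3)c(=O)c2c1OC(C)=O | intermediate
11 | CNP0352342.1, 5,7-dihydroxy-6-[(2R)-2-hydroxy-3-methylbut-3-en-1-yl]-3-(4-methoxyphenyl)-4H-chromen-4-one | C=C(C)[C@H](O)Cc1c(O)cc2occ(-c3ccc(OC)cc3)c(=O)c2c1O | target

**Step count**
Total: 6 steps (steps 5 and 6 are one-flask sequences). Longest linear sequence: 5 (steps 1, 2, 3, 4, 6).

**Three steps most likely to fail**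

Step 6 (the new coupling). Likely failure modes are protodeiodination of 8, a slow tosylate-to-iodide exchange, 1,2-vinyl shift of the homoallylic radical, radical addition to C2 of the chromone, and loss of the β-hydroxyl from the alkylnickel species. The fallback uses known two-electron chemistry and no free radical; it sets out from 5 and 8 and comes back at 11. Silylation of 5 (TBSOTf, 2,6-lutidine, CH2Cl2, −78 °C) gives (2S)-2-[(tert-butyldimethylsilyl)oxy]-3-methylbut-3-en-1-yl 4-methylbenzenesulfonate F1. NaI in refluxing acetone gives tert-butyl{[(2S)-1-iodo-3-methylbut-3-en-2-yl]oxy}dimethylsilane F2. Zinc insertion (Zn dust, LiCl, THF, 25 °C) gives {(2S)-2-[(tert-butyldimethylsilyl)oxy]-3-methylbut-3-en-1-yl}zinc iodide F3. Negishi coupling with 8 (Pd(OAc)2, SPhos, THF, 25 °C, a zerovalent palladium cycle) gives 6-{(2R)-2-[(tert-butyldimethylsilyl)oxy]-3-methylbut-3-en-1-yl}-3-(4-methoxyphenyl)-4-oxo-4H-chromene-5,7-diyl diacetate F4. Bu4NF/AcOH in THF and then NH3/MeOH give 11.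

Step 5 (C6 versus C8 iodination, and over-iodination). The C6 preference of a free 5,7-dihydroxy isoflavone under NIS is the least certain regiochemical call in the route. The fallback blocks the 7-oxygen so that only the chelated 5-hydroxyl directs; it sets out from 6 and comes back at 7. MOMCl and iPr2NEt in CH2Cl2 at 0 °C give 5-hydroxy-7-(methoxymethoxy)-3-(4-methoxyphenyl)-4H-chromen-4-one F5. Benzyltrimethylammonium dichloroiodate with CaCO3 in CH2Cl2/MeOH gives 5-hydroxy-6-iodo-7-(methoxymethoxy)-3-(4-methoxyphenyl)-4H-chromen-4-one F6. HCl in MeOH at 40 °C gives 7, which is acetylated as in step 5 to 8.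

Step 2 (regiochemistry of the dehydration, tertiary chloride formation, volatility of 3). The fallback builds the alkene by carbonyl methylenation instead of elimination; it sets out from 1 and comes back at 3. MeNHOMe·HCl and iPrMgCl in THF at −20 °C give (4R)-N-methoxy-N,2,2-trimethyl-1,3-dioxolane-4-carboxamide F7. MeMgBr in THF at 0 °C gives 1-[(4R)-2,2-dimethyl-1,3-dioxolan-4-yl]ethan-1-one F8. Wittig methylenation (Ph3PCH3Br, KN(SiMe3)2, THF, −78 → 0 °C) gives 3.

**Further compounds**
F1 | step 6 | (2S)-2-[(tert-butyldimethylsilyl)oxy]-3-methylbut-3-en-1-yl 4-methylbenzenesulfonate | C=C(C)[C@H](O[Si](C)(C)C(C)(C)C)COS(=O)(=O)c1ccc(C)cc1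
F2 | step 6 | tert-butyl{[(2S)-1-iodo-3-methylbut-3-en-2-yl]oxy}dimethylsilane | C=C(C)[C@H](O[Si](C)(C)C(C)(C)C)CI
F3 | step 6 | {(2S)-2-[(tert-butyldimethylsilyl)oxy]-3-methylbut-3-en-1-yl}zinc iodide | C=C(C)[C@H](O[Si](C)(C)C(C)(C)C)C[Zn]I
F4 | step 6 | 6-{(2R)-2-[(tert-butyldimethylsilyl)oxy]-3-methylbut-3-en-1-yl}-3-(4-methoxyphenyl)-4-oxo-4H-chromene-5,7-diyl diacetate | C=C(C)[C@H](O[Si](C)(C)C(C)(C)C)Cc1c(OC(C)=O)cc2occ(-c3ccc(OC)cc3)c(=O)c2c1OC(C)=O
F5 | step 5 | 5-hydroxy-7-(methoxymethoxy)-3-(4-methoxyphenyl)-4H-chromen-4-one | COc1ccc(cc1)-c1coc2cc(OCOC)cc(O)c2c1=O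
F6 | step 5 | 5-hydroxy-6-iodo-7-(methoxymethoxy)-3-(4-methoxyphenyl)-4H-chromen-4-one | COc1ccc(cc1)-c1coc2cc(OCOC)c(I)c(O)c2c1=O
F7 | step 2 | (4R)-N-methoxy-N,2,2-trimethyl-1,3-dioxolane-4-carboxamide | CON(C)C(=O)[C@H]1COC(C)(C)O1
F8 | step 2 | 1-[(4R)-2,2-dimethyl-1,3-dioxolan-4-yl]ethan-1-one | CC(=O)[C@H]1COC(C)(C)O1
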